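**Retrosynthetic overview**
1. Target ⇒ (aldehyde oxidation, O-methylation) ⇒ ester C–O bond between 2,4-dimethoxy-6-propylbenzoic acid (ring A) and the 4-OH of 2,4-dihydroxy-6-pentylbenzaldehyde (ring B). The ring B carboxyl is carried as a formyl group until the last step.
2. Ring A acid ⇒ aldehyde ⇒ Vilsmeier formylation of 1,3-dimethoxy-5-propylbenzene.
3. Key C–C bond: aryl–CH2 of the propyl chain, from 1-bromo-3,5-dimethoxybenzene (electrophilic ipso carbon) and propanal. The normally electrophilic carbonyl carbon of propanal is made the nucleophile through its N–H hydrazone (nickel catalysis, loss of N2).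
4. Ring B aldehyde ⇒ Vilsmeier formylation of olivetol.
5. Rings: none is constructed. Both benzene rings are bought intact and only functionalised, ring A first, then ring B.

Assumption: the target has no stereocentre or other stereo element, so the SMILES defines it completely and no enantiomer question arises.

**Route**

Step 1
Reactants: 1 1-bromo-3,5-dimethoxybenzene; 2 propanal; 3 hydrazine hydrate
Product: 6 1,3-dimethoxy-5-propylbenzene, via propanal hydrazone 4 (not isolated), via benzylic diazene 5 (not isolated)
Conditions: 2 (2.0 equiv), N2H4·H2O (2.2 equiv), THF, 4 Å MS, 0 °C to rt, 1 h; then 1, Ni(cod)2 (10 mol %), PMe3 (20 mol %), K3PO4 (2.5 equiv), THF/dioxane, 80 °C, sealed tube, 16 h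
Reagents that add atoms: none
Why: Proposed new method: oxidative addition of 1 to zerovalent nickel gives an aryl nickel bromide (divalent nickel); hydrazone 4, deprotonated by K3PO4, binds through nitrogen and reacts as an aza-allyl anion (EtCH=N–NH− ↔ EtCH(−)–N=NH) that delivers its carbon to the aryl group in the reductive elimination, so the propanal carbonyl carbon serves as a reduced acyl-anion (alkyl carbanion) equivalent toward the equally electrophilic ipso carbon of the bromide; diazene 5 then loses N2 under base through the benzylic anion (Wolff–Kishner manifold) and leaves the CH2 group directly; the closest known reaction type is the nickel-catalysed deoxygenative cross-coupling of aryl halides with N–H hydrazones of aromatic aldehydes, the extension here being an aliphatic aldehyde hydrazone, for which N-arylation and azine formation are the competing paths (hence excess 4 and the small, electron-rich PMe3); no stereocentre is formed.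

Step 2
Reactants: 6 1,3-dimethoxy-5-propylbenzene
Product: 8 2,4-dimethoxy-6-propylbenzaldehyde, via aryl iminium chloride 7 (not isolated)
Conditions: POCl3 (1.3 equiv), DMF, 0 °C to 70 °C, 3 h; then H2O, 0 °C to rt
Reagents that add atoms: N,N-dimethylformamide CN(C)C=O; water O
Why: Vilsmeier–Haack formylation; the chloroiminium ion attacks the carbon flanked by propyl and methoxy (para to the other methoxy) rather than the more hindered site between the two methoxy groups, as established for orcinol and olivetol dimethyl ethers, and hydrolysis of 7 gives the aldehyde.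

Step 3
Reactants: 8 2,4-dimethoxy-6-propylbenzaldehyde
Product: 9 2,4-dimethoxy-6-propylbenzoic acid
Conditions: NaClO2 (3 equiv), NaH2PO4 (3 equiv), 2-methyl-2-butene (10 equiv), t-BuOH/H2O 3:1, rt, 6 h
Reagents that add atoms: sodium chlorite [Na+].[O-]Cl=O
Why: Pinnick oxidation; chlorous acid adds to the aldehyde and fragments to the acid, while 2-methyl-2-butene removes HOCl before it can chlorinate the dimethoxyarene.

Step 4
Reactants: 10 olivetol (5-pentylbenzene-1,3-diol)
Product: 12 2,4-dihydroxy-6-pentylbenzaldehyde, via aryl iminium chloride 11 (not isolated)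
Conditions: POCl3 (1.2 equiv), DMF, 0 °C to rt, 3 h; then H2O, 50 °C, 30 min
Reagents that add atoms: N,N-dimethylformamide CN(C)C=O; water O
Why: Vilsmeier–Haack formylation of the resorcinol at the carbon between OH and pentyl (para to the second OH), the regiochemistry known for olivetol; the product is deactivated against a second formylation.

Step 5
Reactants: 9 2,4-dimethoxy-6-propylbenzoic acid; 12 2,4-dihydroxy-6-pentylbenzaldehyde
Product: 14 4-formyl-3-hydroxy-5-pentylphenyl 2,4-dimethoxy-6-propylbenzoate, via mixed trifluoroacetic anhydride 13 (not isolated)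
Conditions: (CF3CO)2O (3 equiv), toluene, 0 °C to rt, 6 h; aq. NaHCO3 work-up
Reagents that add atoms: none
Why: Depside esterification by the trifluoroacetic anhydride method; 13 ionises toward the 2,4-dimethoxy-stabilised aroyl cation, which overcomes the di-ortho hindrance, and only the free 4-OH of 12 is acylated because the 2-OH is locked in a hydrogen bond to the formyl group.

Step 6
Reactants: 14 4-formyl-3-hydroxy-5-pentylphenyl 2,4-dimethoxy-6-propylbenzoate
Product: 15 4-formyl-3-methoxy-5-pentylphenyl 2,4-dimethoxy-6-propylbenzoate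
Conditions: MeI (3 equiv), K2CO3 (1.5 equiv), dry DMF, rt, 12 h
Reagents that add atoms: iodomethane CI
Why: Williamson O-methylation; carbonate deprotonates the remaining chelated phenol and the phenoxide is methylated, while the di-ortho-substituted aryl benzoate is too hindered to be cleaved by carbonate in dry DMF.

Step 7
Reactants: 15 4-formyl-3-methoxy-5-pentylphenyl 2,4-dimethoxy-6-propylbenzoate
Product: 16 4-[(2,4-dimethoxy-6-propylbenzoyl)oxy]-2-methoxy-6-pentylbenzoic acid
Conditions: NaClO2 (4 equiv), NaH2PO4 (4 equiv), 2-methyl-2-butene (15 equiv), t-BuOH/THF/H2O, rt, 8 h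
Reagents that add atoms: sodium chlorite [Na+].[O-]Cl=O
Why: Pinnick oxidation turns the formyl group into the carboxylic acid under buffered, non-nucleophilic conditions that leave the aryl ester and the methyl ethers untouched, the alkene scavenger preventing ring chlorination.

**Compound list**
1 | 1-bromo-3,5-dimethoxybenzene | COc1cc(Br)cc(OC)c1 | starting material
2 | propanal | CCC=O | starting material
3 | hydrazine hydrate | NN.O | starting material
4 | propanal hydrazone (propylidenehydrazine) | CCC=NN | intermediate
5 | [1-(3,5-dimethoxyphenyl)propyl]diazene | CCC(N=N)c1cc(OC)cc(OC)c1 | intermediate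
6 | 1,3-dimethoxy-5-propylbenzene | CCCc1cc(OC)cc(OC)c1 | intermediate
7 | N-[(2,4-dimethoxy-6-propylphenyl)methylidene]-N-methylmethanaminium chloride | CCCc1cc(OC)cc(OC)c1C=[N+](C)C.[Cl-] | intermediate
8 | 2,4-dimethoxy-6-propylbenzaldehyde | CCCc1cc(OC)cc(OC)c1C=O | intermediate
9 | 2,4-dimethoxy-6-propylbenzoic acid | CCCc1cc(OC)cc(OC)c1C(=O)O | intermediate
10 | olivetol (5-pentylbenzene-1,3-diol) | CCCCCc1cc(O)cc(O)c1 | starting material
11 | N-[(2,4-dihydroxy-6-pentylphenyl)methylidene]-N-methylmethanaminium chloride | CCCCCc1cc(O)cc(O)c1C=[N+](C)C.[Cl-] | intermediate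
12 | 2,4-dihydroxy-6-pentylbenzaldehyde | CCCCCc1cc(O)cc(O)c1C=O | intermediate
13 | 2,4-dimethoxy-6-propylbenzoic trifluoroacetic anhydride | CCCc1cc(OC)cc(OC)c1C(=O)OC(=O)C(F)(F)F | intermediate
14 | 4-formyl-3-hydroxy-5-pentylphenyl 2,4-dimethoxy-6-propylbenzoate | CCCCCc1cc(OC(=O)c2c(CCC)cc(OC)cc2OC)cc(O)c1C=O | intermediate
15 | 4-formyl-3-methoxy-5-pentylphenyl 2,4-dimethoxy-6-propylbenzoate | CCCCCc1cc(OC(=O)c2c(CCC)cc(OC)cc2OC)cc(OC)c1C=O | intermediate
16 | 4-[(2,4-dimethoxy-6-propylbenzoyl)oxy]-2-methoxy-6-pentylbenzoic acid | CCCCCc1cc(OC(=O)c2c(CCC)cc(OC)cc2OC)cc(OC)c1C(=O)O | target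

**Totals**
Total step count: 7. Longest linear sequence: 6 steps (steps 1, 2, 3, 5, 6, 7); step 4 is the one-step side branch.

**Three steps most likely to fail, with fallbacks**

Step 1 (nickel coupling of an aliphatic N–H hydrazone; N-arylation, azine formation or plain Wolff–Kishner reduction of 4 may win). The fallback sets out from 1 and comes back at 6, using a classical dithiane acyl anion with the roles of the partners exchanged. Compound 1 undergoes Br/Li exchange (n-BuLi, THF, −78 °C) and DMF quench to give 3,5-dimethoxybenzaldehyde F1, which is also cheap to buy. F1 with propane-1,3-dithiol and BF3·OEt2 (CH2Cl2, 0 °C) gives 2-(3,5-dimethoxyphenyl)-1,3-dithiane F2. Deprotonation of F2 with n-BuLi (THF, −78 to −30 °C) and alkylation with iodoethane gives 2-(3,5-dimethoxyphenyl)-2-ethyl-1,3-dithiane F3. Raney Ni in refluxing EtOH removes the sulfur and delivers 6.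

Step 5 (esterification of a di-ortho-substituted acid with a phenol that also carries a free formyl group; acylal formation, C-acylation or poor turnover are the risks). The fallback sets out from 10 and 9 and comes back at 16, carrying the ring B carboxyl as a benzyl ester instead of a latent aldehyde. Compound 10 is carboxylated with MeOMgOCO2Me (DMF, 120 °C; then aq. HCl) to 2,4-dihydroxy-6-pentylbenzoic acid F4. Its carboxylate is benzylated (BnBr, KHCO3, DMF, 40 °C) to benzyl 2,4-dihydroxy-6-pentylbenzoate F5. Condensation of F5 with 9 ((CF3CO)2O, toluene, rt) acylates the non-chelated 4-OH and gives benzyl 4-[(2,4-dimethoxy-6-propylbenzoyl)oxy]-2-hydroxy-6-pentylbenzoate F6. Methylation (MeI, K2CO3, DMF) gives benzyl 4-[(2,4-dimethoxy-6-propylbenzoyl)oxy]-2-methoxy-6-pentylbenzoate F7, and hydrogenolysis (H2, Pd/C, EtOAc, rt) gives 16.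

Step 6 (base-mediated methylation of the chelated phenol in the presence of the depside ester; ester cleavage or intermolecular acyl transfer by the phenoxide are the risks). The fallback sets out from 12 and comes back at 15, placing the methyl group before the ester exists. Compound 12 is allylated at the non-chelated 4-OH (allyl bromide 1.05 equiv, KHCO3, acetone, 50 °C) to 4-(allyloxy)-2-hydroxy-6-pentylbenzaldehyde F8. Methylation (MeI, K2CO3, DMF) gives 4-(allyloxy)-2-methoxy-6-pentylbenzaldehyde F9. Deallylation (Pd(PPh3)4 5 mol %, morpholine, THF, rt) gives 4-hydroxy-2-methoxy-6-pentylbenzaldehyde F10. F10 is condensed with 9 ((CF3CO)2O, toluene, rt) to give 15.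

**Further compounds**
F1 | step 1 | 3,5-dimethoxybenzaldehyde | COc1cc(C=O)cc(OC)c1
F2 | step 1 | 2-(3,5-dimethoxyphenyl)-1,3-dithiane | COc1cc(cc(OC)c1)C1SCCCS1
F3 | step 1 | 2-(3,5-dimethoxyphenyl)-2-ethyl-1,3-dithiane | CCC1(SCCCS1)c1cc(OC)cc(OC)c1
F4 | step 5 | 2,4-dihydroxy-6-pentylbenzoic acid | CCCCCc1cc(O)cc(O)c1C(=O)O
F5 | step 5 | benzyl 2,4-dihydroxy-6-pentylbenzoate | CCCCCc1cc(O)cc(O)c1C(=O)OCc1ccccc1
F6 | step 5 | benzyl 4-[(2,4-dimethoxy-6-propylbenzoyl)oxy]-2-hydroxy-6-pentylbenzoate | CCCCCc1cc(OC(=O)c2c(CCC)cc(OC)cc2OC)cc(O)c1C(=O)OCc1ccccc1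
F7 | step 5 | benzyl 4-[(2,4-dimethoxy-6-propylbenzoyl)oxy]-2-methoxy-6-pentylbenzoate | CCCCCc1cc(OC(=O)c2c(CCC)cc(OC)cc2OC)cc(OC)c1C(=O)OCc1ccccc1
F8 | step 6 | 4-(allyloxy)-2-hydroxy-6-pentylbenzaldehyde | CCCCCc1cc(OCC=C)cc(O)c1C=O
F9 | step 6 | 4-(allyloxy)-2-methoxy-6-pentylbenzaldehyde | CCCCCc1cc(OCC=C)cc(OC)c1C=O
F10 | step 6 | 4-hydroxy-2-methoxy-6-pentylbenzaldehyde | CCCCCc1cc(O)cc(OC)c1C=O
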